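**Retrosynthetic overview**
- Target 5 ⇒ 8-bromide 4 + MeOH: the C8–OMe bond is made last, by a visible-light nickel/iridium C(aryl)–O coupling at room temperature.
- 4 ⇒ tetramethyl ether 3 by C8-selective electrophilic bromination of ring A.
- 3 ⇒ (2S)-hesperetin 1 by exhaustive O-methylation under non-enolising conditions.
- No ring is built: rings A, B and the pyranone ring C, and the C2 (S) stereocentre, are all bought in 1 and only carried through.

Assumption: (2S)-hesperetin (natural citrus flavanone, sold as the S enantiomer) is used at ≥98% ee, checked by chiral HPLC before use.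

**Step 1**
Reactants: 1 (2S)-hesperetin
Product: 3 (2S)-2-(3,4-dimethoxyphenyl)-5,7-dimethoxychroman-4-one, via (2S)-hesperetin 7,3'-di-O-methyl ether 2 (not isolated)
Conditions: MeOH (10 equiv), PPh3 (4.5 equiv), DIAD (4.5 equiv), THF, 0 °C → 40 °C
Reagents that add atoms: methanol, CO
Why: Mitsunobu O-methylation, in which 7-OH and 3'-OH react first and the carbonyl-chelated 5-OH last (so 2 builds up), under conditions too weakly basic to enolise C3, so the retro-oxa-Michael opening to the chalcone that racemises flavanones under carbonate or alkoxide methylation is avoided and the bought C2 (S) centre is carried through untouched.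

**Step 2**
Reactants: 3 (2S)-2-(3,4-dimethoxyphenyl)-5,7-dimethoxychroman-4-one
Product: 4 (2S)-8-bromo-2-(3,4-dimethoxyphenyl)-5,7-dimethoxychroman-4-one
Conditions: NBS (1.02 equiv), MeCN, −10 → 0 °C, dark
Reagents that add atoms: N-bromosuccinimide, O=C1CCC(=O)N1Br
Why: Electrophilic aromatic bromination (NBS/MeCN nuclear bromination of methoxyarenes), in which ring A with its three oxygen donors is far more nucleophilic than the veratryl ring B and C8 (para to 5-OMe) is preferred over C6, which is screened by the 5-OMe methyl turned away from the peri carbonyl, the same C8 preference shown by 5,7-dialkoxy flavones and flavans; the neutral, cold, dark conditions leave C3 and the C2 (S) centre alone.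

**Step 3**
Reactants: 4 (2S)-8-bromo-2-(3,4-dimethoxyphenyl)-5,7-dimethoxychroman-4-one
Product: 5 (2S)-2-(3,4-dimethoxyphenyl)-5,7,8-trimethoxychroman-4-one
Conditions: MeOH (10 equiv), NiBr2(dme) (10 mol%), dtbbpy (12 mol%), [Ir(dF(CF3)ppy)2(dtbbpy)]PF6 (1 mol%), quinuclidine (10 mol%), K2CO3 (1.1 equiv), degassed MeCN, 450 nm LEDs, 25 °C
Reagents that add atoms: methanol, CO
Why: Proposed new method: nickel/iridium dual photoredox C(aryl)–O coupling applied to a doubly ortho-oxygenated, electron-rich bromoarene on a base-labile enantiopure flavanone, a substrate class on which it has not been shown; blue light excites the iridium complex, which oxidises quinuclidine and feeds the nickel cycle, a monovalent nickel–bipyridine species inserts into C8–Br (helped by the acyl group meta to bromine and the small, coordinating ortho oxygens), carbonate-assisted exchange with MeOH gives an aryl nickel methoxide, and its one-electron oxidation to trivalent nickel triggers C8–O reductive elimination, which ortho crowding accelerates; at 25 °C with only catalytic soluble amine and suspended K2CO3, C3 is not enolised and C2 stays S; the closest known reactions are the nickel/photoredox etherification of unhindered aryl bromides with alcohols and the hot CuBr/NaOMe bromide-to-methoxy exchange on 8-bromoflavones, which would open this flavanone.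

**Compound list**
1 | (2S)-hesperetin, (2S)-5,7-dihydroxy-2-(3-hydroxy-4-methoxyphenyl)chroman-4-one | COc1ccc([C@@H]2CC(=O)c3c(O)cc(O)cc3O2)cc1O | starting material
2 | (2S)-hesperetin 7,3'-di-O-methyl ether, (2S)-5-hydroxy-2-(3,4-dimethoxyphenyl)-7-methoxychroman-4-one | COc1ccc([C@@H]2CC(=O)c3c(O)cc(OC)cc3O2)cc1OC | intermediate
3 | (2S)-2-(3,4-dimethoxyphenyl)-5,7-dimethoxychroman-4-one | COc1ccc([C@@H]2CC(=O)c3c(OC)cc(OC)cc3O2)cc1OC | intermediate
4 | (2S)-8-bromo-2-(3,4-dimethoxyphenyl)-5,7-dimethoxychroman-4-one | COc1ccc([C@@H]2CC(=O)c3c(OC)cc(OC)c(Br)c3O2)cc1OC | intermediate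
5 | (2S)-2-(3,4-dimethoxyphenyl)-5,7,8-trimethoxychroman-4-one | COc1ccc([C@@H]2CC(=O)c3c(OC)cc(OC)c(OC)c3O2)cc1OC | target

**Totals**
Total step count: 3. Longest linear sequence: 3.

**Steps most likely to fail**

Step 3 (the proposed new coupling). Insertion of nickel into the crowded, electron-rich C8–Br bond may be slow, giving mainly protodebromination back to 3 (recyclable). The C2 centre may also erode, through carbonate-induced ring opening or hydrogen abstraction at C2–H by the quinuclidine radical cation; check ee by chiral HPLC. The fallback uses only known chemistry, sets out from 4 and comes back at 5. NaBH4 (MeOH/THF, 0 °C) reduces the ketone to the 2,4-cis alcohol (2S,4S)-8-bromo-2-(3,4-dimethoxyphenyl)-5,7-dimethoxychroman-4-ol F1. With the carbonyl gone, retro-oxa-Michael opening is impossible, so the classical Ullmann methoxylation (CuBr, NaOMe, MeOH/DMF, 100 °C) can be used to give (2S,4S)-2-(3,4-dimethoxyphenyl)-5,7,8-trimethoxychroman-4-ol F2. Dess–Martin periodinane buffered with NaHCO3 (CH2Cl2, 0 °C) then restores the ketone and delivers 5.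

Step 1. The chelated 5-OH may stall at 2, or forcing it may cost some ee. The fallback sets out from 1 and comes back at 3. NaBH4 reduction gives (2S,4S)-2-(3-hydroxy-4-methoxyphenyl)chromane-4,5,7-triol F3, kept neutral and used crude. Its three phenols, none chelated any more and with no carbonyl to allow ring opening, are methylated with MeI/K2CO3 in acetone to (2S,4S)-2-(3,4-dimethoxyphenyl)-5,7-dimethoxychroman-4-ol F4. Buffered Dess–Martin oxidation returns 3.

Step 2. Bromination may give C6/C8 mixtures, the 6,8-dibromide or C3 bromination. The fallback replaces steric control by phenol-directed para oxidation; it sets out from 2 (isolated by running step 1 with 2.1 equiv of PPh3 and DIAD at 0 °C) and comes back at 5, bypassing 3 and 4. PhI(OAc)2 (2.2 equiv) in MeOH at 0 °C oxidises the free 5-phenol twice at its para position C8 to the quinone monoketal (2S)-2-(3,4-dimethoxyphenyl)-7,8,8-trimethoxy-2,3-dihydro-4H-chromene-4,5(8H)-dione F5. Zn in AcOH reduces it to (2S)-5-hydroxy-2-(3,4-dimethoxyphenyl)-7,8-dimethoxychroman-4-one F6. Mitsunobu methylation of the remaining 5-OH (MeOH, PPh3, DIAD, THF) gives 5.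

**Further compounds**
F1 | step 3 | (2S,4S)-8-bromo-2-(3,4-dimethoxyphenyl)-5,7-dimethoxychroman-4-ol | COc1ccc([C@@H]2C[C@H](O)c3c(OC)cc(OC)c(Br)c3O2)cc1OC
F2 | step 3 | (2S,4S)-2-(3,4-dimethoxyphenyl)-5,7,8-trimethoxychroman-4-ol | COc1ccc([C@@H]2C[C@H](O)c3c(OC)cc(OC)c(OC)c3O2)cc1OC
F3 | step 1 | (2S,4S)-2-(3-hydroxy-4-methoxyphenyl)chromane-4,5,7-triol | COc1ccc([C@@H]2C[C@H](O)c3c(O)cc(O)cc3O2)cc1O
F4 | step 1 | (2S,4S)-2-(3,4-dimethoxyphenyl)-5,7-dimethoxychroman-4-ol | COc1ccc([C@@H]2C[C@H](O)c3c(OC)cc(OC)cc3O2)cc1OC
F5 | step 2 | (2S)-2-(3,4-dimethoxyphenyl)-7,8,8-trimethoxy-2,3-dihydro-4H-chromene-4,5(8H)-dione | COc1ccc([C@@H]2CC(=O)C3=C(O2)C(OC)(OC)C(OC)=CC3=O)cc1OC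
F6 | step 2 | (2S)-5-hydroxy-2-(3,4-dimethoxyphenyl)-7,8-dimethoxychroman-4-one | COc1ccc([C@@H]2CC(=O)c3c(O)cc(OC)c(OC)c3O2)cc1OC
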